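## Retrosynthetic overview

1. Numbering: chain C1 (CH2OH) to C12; ring C13 (quaternary), C14 (CHEt), C15 (C=O), C16=C17, C18 (C(OH)Me). The last C–C bond is C10–C11: chain sulfone 35 is alkylated with ring iodide 12, then desulfonylated and deprotected with acid, which also unmasks the C15 enone.
2. Ring fragment 12: the carbocycle is never built; it is the ring of quinone monoketal 1. C14 comes from a copper-catalysed asymmetric Et2Zn addition (first stereocentre), C13 from methylation then allylation anti to ethyl, C18 from MeLi addition; the allyl group is cut to CH2CH2I.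
3. Chain fragment 35: C7=C8 Wittig (aldehyde 32 + phosphonium salt 19) then hydrogenation; C5/C6 by iridium-catalysed anti-crotylation; C2/C3 by ketoreductase dynamic kinetic resolution of α-ethyl β-keto ester 23.
4. C8–C10 fragment 19: from (R)-Roche ester, made with an ene-reductase.
5. Rings formed: only the temporary 1,3-dioxane (acetonide, step 19), opened again in step 28.

Assumption: the absolute sense of each chiral catalyst or enzyme is taken from the closest precedents and checked (Mosher ester or optical rotation) at 2, 14, 24 and 29; if reversed, the mirror-image ligand or an enantiocomplementary enzyme of the same class is used with nothing else changed.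

## Route

**Ring fragment**

Step 1
Reactants: 1 4,4-dimethoxycyclohexa-2,5-dien-1-one
Product: 2 (5R)-5-ethyl-4,4-dimethoxycyclohex-2-en-1-one
Conditions: Et2Zn (1.5 equiv), Cu(OTf)2 (2 mol %), (S,R,R)-phosphoramidite from BINOL and bis(1-phenylethyl)amine (4 mol %), toluene, −25 °C; then H2O
Reagents that add atoms: diethylzinc (Et2Zn) CC[Zn]CC
Why: copper-catalysed asymmetric conjugate addition (Feringa type) desymmetrises the dienone, the chiral copper–phosphoramidite complex selecting one of the two enantiotopic faces of an enone unit so that the ethyl-bearing carbon (future C14) is formed as R in about 97% ee.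

Step 2
Reactants: 2 (5R)-5-ethyl-4,4-dimethoxycyclohex-2-en-1-one
Product: 4 (5R,6RS)-5-ethyl-4,4-dimethoxy-6-methylcyclohex-2-en-1-one, via lithium dienolate 3 (not isolated)
Conditions: LiN(i-Pr)2, THF, −78 °C; MeI, −78 → −40 °C
Reagents that add atoms: iodomethane IC
Why: kinetic α'-deprotonation is the only enolisation open to this enone (the γ carbon is a ketal) and the enolate is methylated (enolate alkylation); the new centre is a mixture that is erased in step 3.

Step 3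
Reactants: 4 (5R,6RS)-5-ethyl-4,4-dimethoxy-6-methylcyclohex-2-en-1-one
Product: 6 (5R,6R)-5-ethyl-4,4-dimethoxy-6-methyl-6-(prop-2-en-1-yl)cyclohex-2-en-1-one, via methylated lithium dienolate 5 (not isolated)
Conditions: LiN(i-Pr)2, THF/DMPU, −78 °C; allyl bromide, −78 → −20 °C
Reagents that add atoms: allyl bromide C=CCBr
Why: enolate alkylation builds the quaternary carbon, allyl bromide attacking the planar enolate anti to the neighbouring pseudo-axial ethyl group (1,2-induction), so allyl ends trans and methyl cis to ethyl (C13 R).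

Step 4
Reactants: 6 (5R,6R)-5-ethyl-4,4-dimethoxy-6-methyl-6-(prop-2-en-1-yl)cyclohex-2-en-1-one
Product: 7 (1R,5R,6R)-5-ethyl-4,4-dimethoxy-1,6-dimethyl-6-(prop-2-en-1-yl)cyclohex-2-en-1-ol
Conditions: MeLi, THF, −78 °C; then H2O
Reagents that add atoms: methyllithium (MeLi) [Li]C
Why: organolithium 1,2-addition to a non-enolisable enone, MeLi entering anti to the ethyl group (pseudo-axial next to the ketal, screening its own face) and anti to the C6 methyl, which puts OH cis to ethyl (C18 R).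

Step 5
Reactants: 7 (1R,5R,6R)-5-ethyl-4,4-dimethoxy-1,6-dimethyl-6-(prop-2-en-1-yl)cyclohex-2-en-1-ol
Product: 8 {[(1R,5R,6R)-5-ethyl-4,4-dimethoxy-1,6-dimethyl-6-(prop-2-en-1-yl)cyclohex-2-en-1-yl]oxy}triethylsilane
Conditions: Et3SiOTf, 2,6-lutidine, CH2Cl2, −78 → 0 °C
Reagents that add atoms: triethylsilyl trifluoromethanesulfonate CC[Si](CC)(CC)OS(=O)(=O)C(F)(F)F
Why: silyl triflate silylation of the hindered tertiary alcohol, needed so that its alkoxide cannot later displace the iodide to a cyclic ether; no stereocentre is touched.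

Step 6
Reactants: 8 {[(1R,5R,6R)-5-ethyl-4,4-dimethoxy-1,6-dimethyl-6-(prop-2-en-1-yl)cyclohex-2-en-1-yl]oxy}triethylsilane
Product: 10 2-[(1R,2R,6R)-6-ethyl-5,5-dimethoxy-1,2-dimethyl-2-[(triethylsilyl)oxy]cyclohex-3-en-1-yl]acetaldehyde, via vicinal diol 9 (not isolated)
Conditions: OsO4 (2 mol %), NaIO4 (4 equiv), 2,6-lutidine, dioxane/H2O (3:1), rt
Reagents that add atoms: osmium tetroxide (OsO4) O=[Os](=O)(=O)=O; sodium periodate (NaIO4) [Na+].[O-]I(=O)(=O)=O
Why: Lemieux–Johnson oxidative cleavage, OsO4 dihydroxylating the unhindered terminal alkene much faster than the ring alkene that is flanked by two fully substituted carbons.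

Step 7
Reactants: 10 2-[(1R,2R,6R)-6-ethyl-5,5-dimethoxy-1,2-dimethyl-2-[(triethylsilyl)oxy]cyclohex-3-en-1-yl]acetaldehyde
Product: 11 2-[(1R,2R,6R)-6-ethyl-5,5-dimethoxy-1,2-dimethyl-2-[(triethylsilyl)oxy]cyclohex-3-en-1-yl]ethan-1-ol
Conditions: NaBH4, MeOH, 0 °C
Reagents that add atoms: none
Why: simple borohydride reduction of the only carbonyl group present.

Step 8
Reactants: 11 2-[(1R,2R,6R)-6-ethyl-5,5-dimethoxy-1,2-dimethyl-2-[(triethylsilyl)oxy]cyclohex-3-en-1-yl]ethan-1-ol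
Product: 12 {[(1R,5R,6R)-5-ethyl-6-(2-iodoethyl)-4,4-dimethoxy-1,6-dimethylcyclohex-2-en-1-yl]oxy}triethylsilane
Conditions: I2, PPh3, imidazole, CH2Cl2, 0 °C → rt
Reagents that add atoms: iodine [I][I]
Why: Appel-type (Garegg–Samuelsson) iodination of the primary alcohol under imidazole-buffered conditions that spare the ketal and the silyl ether.

**C8–C10 fragment**

Step 9
Reactants: 13 methyl 2-(hydroxymethyl)prop-2-enoate
Product: 14 methyl (2R)-3-hydroxy-2-methylpropanoate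
Conditions: ene-reductase (flavin-dependent, old-yellow-enzyme family), NAD+ (cat.), formate dehydrogenase, HCO2Na, Tris·HCl buffer pH 7.5, 30 °C
Reagents that add atoms: none
Why: ene-reductase asymmetric C=C bioreduction, hydride going to the β-carbon and a proton to one face of the α-carbon in the active site, which gives the (R)-Roche ester in >98% ee.

Step 10
Reactants: 14 methyl (2R)-3-hydroxy-2-methylpropanoate
Product: 15 methyl (2S)-2-methyl-3-(phenylsulfanyl)propanoate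
Conditions: PhSSPh, n-Bu3P, THF, rt
Reagents that add atoms: diphenyl disulfide c1ccccc1SSc1ccccc1
Why: Hata thioetherification, an SN2 displacement of the alkoxyphosphonium by thiophenolate at the primary carbon that leaves the stereocentre untouched (descriptor changes by priority only).

Step 11
Reactants: 15 methyl (2S)-2-methyl-3-(phenylsulfanyl)propanoate
Product: 16 (2S)-2-methyl-3-(phenylsulfanyl)propan-1-ol
Conditions: LiAlH4, THF, 0 °C
Reagents that add atoms: none
Why: hydride reduction of the ester, done before sulfur oxidation so that no β-sulfonyl ester, which could eliminate and racemise, is ever present.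

Step 12
Reactants: 16 (2S)-2-methyl-3-(phenylsulfanyl)propan-1-ol
Product: 17 (2S)-2-methyl-3-(phenylsulfonyl)propan-1-ol
Conditions: 30% H2O2, (NH4)6Mo7O24·4H2O (cat.), EtOH, 0 °C → rt
Reagents that add atoms: hydrogen peroxide OO
Why: molybdate-catalysed oxidation of sulfide to sulfone, which does not touch the primary alcohol.

Step 13
Reactants: 17 (2S)-2-methyl-3-(phenylsulfonyl)propan-1-ol
Product: 18 {[(2R)-3-iodo-2-methylpropyl]sulfonyl}benzene
Conditions: I2, PPh3, imidazole, CH2Cl2, 0 °C → rt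
Reagents that add atoms: iodine [I][I]
Why: Appel-type iodination at the primary carbon; the stereocentre is not involved.

Step 14
Reactants: 18 {[(2R)-3-iodo-2-methylpropyl]sulfonyl}benzene
Product: 19 [(2S)-2-methyl-3-(phenylsulfonyl)propyl]triphenylphosphonium iodide
Conditions: PPh3, MeCN, reflux
Reagents that add atoms: triphenylphosphine c1ccccc1P(c1ccccc1)c1ccccc1
Why: SN2 quaternisation of the primary iodide gives the Wittig salt.

**Chain fragment**

Step 15
Reactants: 20 ethyl 3-oxobutanoate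
Product: 21 ethyl 2-ethyl-3-oxobutanoate (racemic)
Conditions: EtI, K2CO3, acetone, reflux
Reagents that add atoms: iodoethane ICC
Why: acetoacetic ester C-alkylation of the stabilised enolate.

Step 16
Reactants: 21 ethyl 2-ethyl-3-oxobutanoate (racemic)
Product: 23 ethyl 5-(benzyloxy)-2-ethyl-3-oxopentanoate (racemic), via sodium lithium dianion 22 (not isolated)
Conditions: NaH, THF, 0 °C; n-BuLi, 0 °C; BnOCH2Cl, −78 → 0 °C; then 1 M HCl
Reagents that add atoms: benzyl chloromethyl ether ClCOCc1ccccc1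
Why: Weiler dianion alkylation, the terminal (γ) carbanion being the more nucleophilic site.

Step 17
Reactants: 23 ethyl 5-(benzyloxy)-2-ethyl-3-oxopentanoate (racemic)
Product: 24 ethyl (2S,3R)-5-(benzyloxy)-2-ethyl-3-hydroxypentanoate
Conditions: ketoreductase (NADPH-dependent, chosen from a commercial panel for the syn-(2S,3R) product), NADP+ (cat.), i-PrOH (10% v/v), potassium phosphate buffer pH 7.0, MgSO4 (2 mM), 30 °C
Reagents that add atoms: none
Why: ketoreductase-catalysed dynamic kinetic resolution, C2 epimerising through the enol at pH 7 while the enzyme reduces only the 2S ketone from one carbonyl face, which sets C2 and C3 together as the syn pair.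

Step 18
Reactants: 24 ethyl (2S,3R)-5-(benzyloxy)-2-ethyl-3-hydroxypentanoate
Product: 25 (2R,3R)-5-(benzyloxy)-2-ethylpentane-1,3-diol
Conditions: LiAlH4, THF, 0 °C
Reagents that add atoms: none
Why: hydride reduction of the ester to C1H2OH (the C2 descriptor changes by priority only).

Step 19
Reactants: 25 (2R,3R)-5-(benzyloxy)-2-ethylpentane-1,3-diol
Product: 26 (4R,5R)-4-[2-(benzyloxy)ethyl]-5-ethyl-2,2-dimethyl-1,3-dioxane
Conditions: Me2C(OMe)2, pyridinium p-toluenesulfonate (cat.), CH2Cl2, rt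
Reagents that add atoms: 2,2-dimethoxypropane COC(C)(C)OC
Why: acid-catalysed transketalisation closes the six-membered acetonide over the C1 and C3 hydroxyls.

Step 20
Reactants: 26 (4R,5R)-4-[2-(benzyloxy)ethyl]-5-ethyl-2,2-dimethyl-1,3-dioxane
Product: 27 2-[(4R,5R)-5-ethyl-2,2-dimethyl-1,3-dioxan-4-yl]ethan-1-ol
Conditions: H2 (1 atm), 10% Pd/C, EtOAc, rt
Reagents that add atoms: none
Why: hydrogenolysis of the benzyl ether under neutral conditions that keep the acetonide.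

Step 21
Reactants: 27 2-[(4R,5R)-5-ethyl-2,2-dimethyl-1,3-dioxan-4-yl]ethan-1-ol
Product: 29 (2S,3R)-1-[(4R,5R)-5-ethyl-2,2-dimethyl-1,3-dioxan-4-yl]-3-methylpent-4-en-2-ol, via dioxanylacetaldehyde 28 (not isolated)
Conditions: [Ir(cod)Cl]2 (2.5 mol %), (R)-SEGPHOS (5 mol %), 4-cyano-3-nitrobenzoic acid (10 mol %), Cs2CO3 (20 mol %), racemic but-3-en-2-yl acetate (2 equiv), THF, 90 °C
Reagents that add atoms: but-3-en-2-yl acetate CC(OC(C)=O)C=C
Why: Krische iridium-catalysed transfer-hydrogenative crotylation, the alcohol being dehydrogenated to the aldehyde, which the (E)-crotyliridium species attacks through a closed chair transition state to give the anti C5/C6 pair (5S,6R) under control of the chiral iridium complex.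

Step 22
Reactants: 29 (2S,3R)-1-[(4R,5R)-5-ethyl-2,2-dimethyl-1,3-dioxan-4-yl]-3-methylpent-4-en-2-ol
Product: 30 tert-butyl{[(2S,3R)-1-[(4R,5R)-5-ethyl-2,2-dimethyl-1,3-dioxan-4-yl]-3-methylpent-4-en-2-yl]oxy}dimethylsilane
Conditions: t-BuMe2SiOTf, 2,6-lutidine, CH2Cl2, −78 → 0 °C
Reagents that add atoms: tert-butyldimethylsilyl trifluoromethanesulfonate CC(C)(C)[Si](C)(C)OS(=O)(=O)C(F)(F)F
Why: silyl triflate silylation of the secondary alcohol, so that the next aldehyde is not a free β-hydroxy aldehyde.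

Step 23
Reactants: 30 tert-butyl{[(2S,3R)-1-[(4R,5R)-5-ethyl-2,2-dimethyl-1,3-dioxan-4-yl]-3-methylpent-4-en-2-yl]oxy}dimethylsilane
Product: 32 (2S,3S)-3-[(tert-butyldimethylsilyl)oxy]-4-[(4R,5R)-5-ethyl-2,2-dimethyl-1,3-dioxan-4-yl]-2-methylbutanal, via secondary ozonide 31 (not isolated)
Conditions: O3, CH2Cl2, −78 °C; then PPh3, −78 °C → rt
Reagents that add atoms: ozone [O-][O+]=O
Why: ozonolysis with reductive work-up cleaves the only alkene to the C7 aldehyde without epimerising the α-methyl centre (descriptor changes by priority only).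

Step 24
Reactants: 32 (2S,3S)-3-[(tert-butyldimethylsilyl)oxy]-4-[(4R,5R)-5-ethyl-2,2-dimethyl-1,3-dioxan-4-yl]-2-methylbutanal; 19 [(2S)-2-methyl-3-(phenylsulfonyl)propyl]triphenylphosphonium iodide
Product: 34 {[(2S,3Z,5R,6S)-6-[(tert-butyldimethylsilyl)oxy]-7-[(4R,5R)-5-ethyl-2,2-dimethyl-1,3-dioxan-4-yl]-2,5-dimethylhept-3-en-1-yl]sulfonyl}benzene, via phosphorus ylide 33 (not isolated)
Conditions: 19, KN(SiMe3)2, THF, −78 → 0 °C; then 32, −78 °C → rt
Reagents that add atoms: none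
Why: Wittig olefination with a non-stabilised ylide (the P-bound CH2 is far more acidic than the sulfonyl CH2) joins C7 to C8 at low temperature without loss of the C6 configuration; the alkene geometry is irrelevant.

Step 25
Reactants: 34 {[(2S,3Z,5R,6S)-6-[(tert-butyldimethylsilyl)oxy]-7-[(4R,5R)-5-ethyl-2,2-dimethyl-1,3-dioxan-4-yl]-2,5-dimethylhept-3-en-1-yl]sulfonyl}benzene
Product: 35 {[(2S,5R,6S)-6-[(tert-butyldimethylsilyl)oxy]-7-[(4R,5R)-5-ethyl-2,2-dimethyl-1,3-dioxan-4-yl]-2,5-dimethylheptyl]sulfonyl}benzene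
Conditions: H2 (1 atm), 10% Pd/C, EtOAc, rt
Reagents that add atoms: none
Why: catalytic hydrogenation saturates the only alkene, done while no ring alkene is present in the molecule.

**Union and finish**

Step 26
Reactants: 35 {[(2S,5R,6S)-6-[(tert-butyldimethylsilyl)oxy]-7-[(4R,5R)-5-ethyl-2,2-dimethyl-1,3-dioxan-4-yl]-2,5-dimethylheptyl]sulfonyl}benzene; 12 {[(1R,5R,6R)-5-ethyl-6-(2-iodoethyl)-4,4-dimethoxy-1,6-dimethylcyclohex-2-en-1-yl]oxy}triethylsilane
Product: 37 {[(1R,5R,6R)-6-[(3RS,4S,7R,8S)-8-[(tert-butyldimethylsilyl)oxy]-9-[(4R,5R)-5-ethyl-2,2-dimethyl-1,3-dioxan-4-yl]-4,7-dimethyl-3-(phenylsulfonyl)nonyl]-5-ethyl-4,4-dimethoxy-1,6-dimethylcyclohex-2-en-1-yl]oxy}triethylsilane, via lithiated sulfone 36 (not isolated)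
Conditions: 35, n-BuLi (0.98 equiv), THF/HMPA, −78 °C; then 12, −78 → −20 °C
Reagents that add atoms: none
Why: SN2 alkylation of the α-sulfonyl carbanion by the primary iodide forms the C10–C11 bond with no new alkene to reduce; the sulfone-bearing centre is a mixture that is removed in step 27.

Step 27
Reactants: 37 {[(1R,5R,6R)-6-[(3RS,4S,7R,8S)-8-[(tert-butyldimethylsilyl)oxy]-9-[(4R,5R)-5-ethyl-2,2-dimethyl-1,3-dioxan-4-yl]-4,7-dimethyl-3-(phenylsulfonyl)nonyl]-5-ethyl-4,4-dimethoxy-1,6-dimethylcyclohex-2-en-1-yl]oxy}triethylsilane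
Product: 38 {[(1R,5R,6R)-6-[(4R,7R,8S)-8-[(tert-butyldimethylsilyl)oxy]-9-[(4R,5R)-5-ethyl-2,2-dimethyl-1,3-dioxan-4-yl]-4,7-dimethylnonyl]-5-ethyl-4,4-dimethoxy-1,6-dimethylcyclohex-2-en-1-yl]oxy}triethylsilane
Conditions: 6% Na(Hg), Na2HPO4, MeOH/THF, −20 → 0 °C
Reagents that add atoms: none
Why: reductive desulfonylation by electron transfer replaces the C–S bond by C–H and leaves the isolated ring alkene, the ketal and the silyl ethers alone.

Step 28
Reactants: 38 {[(1R,5R,6R)-6-[(4R,7R,8S)-8-[(tert-butyldimethylsilyl)oxy]-9-[(4R,5R)-5-ethyl-2,2-dimethyl-1,3-dioxan-4-yl]-4,7-dimethylnonyl]-5-ethyl-4,4-dimethoxy-1,6-dimethylcyclohex-2-en-1-yl]oxy}triethylsilane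
Product: 39 (4R,5R,6R)-5-[(4R,7R,8S,10R,11R)-8,10-dihydroxy-11-(hydroxymethyl)-4,7-dimethyltridecyl]-6-ethyl-4-hydroxy-4,5-dimethylcyclohex-2-en-1-one
Conditions: 3 M aq. HCl/THF (1:4), 0 °C → rt
Reagents that add atoms: water O
Why: one acid hydrolysis converts the allylic dimethyl ketal into the conjugated enone (the p-quinol ketal route to 4-hydroxy-enones) and removes the acetonide and both silyl ethers, under conditions too mild to enolise the hindered C14 centre.

## Compound list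

1 | 4,4-dimethoxycyclohexa-2,5-dien-1-one | COC1(OC)C=CC(=O)C=C1 | starting material
2 | (5R)-5-ethyl-4,4-dimethoxycyclohex-2-en-1-one | O=C1C[C@@H](CC)C(OC)(OC)C=C1 | intermediate
3 | lithium dienolate of 2 (not isolated) | [Li+].[O-]C1=C[C@@H](CC)C(OC)(OC)C=C1 | intermediate
4 | (5R,6RS)-5-ethyl-4,4-dimethoxy-6-methylcyclohex-2-en-1-one (C6 epimers) | O=C1C(C)[C@@H](CC)C(OC)(OC)C=C1 | intermediate
5 | methylated lithium dienolate of 4 (not isolated) | [Li+].[O-]C1=C(C)[C@@H](CC)C(OC)(OC)C=C1 | intermediate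
6 | (5R,6R)-5-ethyl-4,4-dimethoxy-6-methyl-6-(prop-2-en-1-yl)cyclohex-2-en-1-one | C=CC[C@]1(C)[C@@H](CC)C(OC)(OC)C=CC1=O | intermediate
7 | (1R,5R,6R)-5-ethyl-4,4-dimethoxy-1,6-dimethyl-6-(prop-2-en-1-yl)cyclohex-2-en-1-ol | C=CC[C@]1(C)[C@@H](CC)C(OC)(OC)C=C[C@@]1(C)O | intermediate
8 | {[(1R,5R,6R)-5-ethyl-4,4-dimethoxy-1,6-dimethyl-6-(prop-2-en-1-yl)cyclohex-2-en-1-yl]oxy}triethylsilane | C=CC[C@]1(C)[C@@H](CC)C(OC)(OC)C=C[C@@]1(C)O[Si](CC)(CC)CC | intermediate
9 | 3-[(1R,2R,6R)-6-ethyl-5,5-dimethoxy-1,2-dimethyl-2-[(triethylsilyl)oxy]cyclohex-3-en-1-yl]propane-1,2-diol (carbinol epimers; not isolated) | OCC(O)C[C@]1(C)[C@@H](CC)C(OC)(OC)C=C[C@@]1(C)O[Si](CC)(CC)CC | intermediate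
10 | 2-[(1R,2R,6R)-6-ethyl-5,5-dimethoxy-1,2-dimethyl-2-[(triethylsilyl)oxy]cyclohex-3-en-1-yl]acetaldehyde | O=CC[C@]1(C)[C@@H](CC)C(OC)(OC)C=C[C@@]1(C)O[Si](CC)(CC)CC | intermediate
11 | 2-[(1R,2R,6R)-6-ethyl-5,5-dimethoxy-1,2-dimethyl-2-[(triethylsilyl)oxy]cyclohex-3-en-1-yl]ethan-1-ol | OCC[C@]1(C)[C@@H](CC)C(OC)(OC)C=C[C@@]1(C)O[Si](CC)(CC)CC | intermediate
12 | {[(1R,5R,6R)-5-ethyl-6-(2-iodoethyl)-4,4-dimethoxy-1,6-dimethylcyclohex-2-en-1-yl]oxy}triethylsilane | ICC[C@]1(C)[C@@H](CC)C(OC)(OC)C=C[C@@]1(C)O[Si](CC)(CC)CC | intermediate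
13 | methyl 2-(hydroxymethyl)prop-2-enoate | C=C(CO)C(=O)OC | starting material
14 | methyl (2R)-3-hydroxy-2-methylpropanoate | COC(=O)[C@H](C)CO | intermediate
15 | methyl (2S)-2-methyl-3-(phenylsulfanyl)propanoate | COC(=O)[C@H](C)CSc1ccccc1 | intermediate
16 | (2S)-2-methyl-3-(phenylsulfanyl)propan-1-ol | OC[C@H](C)CSc1ccccc1 | intermediate
17 | (2S)-2-methyl-3-(phenylsulfonyl)propan-1-ol | OC[C@H](C)CS(=O)(=O)c1ccccc1 | intermediate
18 | {[(2R)-3-iodo-2-methylpropyl]sulfonyl}benzene | IC[C@H](C)CS(=O)(=O)c1ccccc1 | intermediate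
19 | [(2S)-2-methyl-3-(phenylsulfonyl)propyl]triphenylphosphonium iodide | [I-].c1ccccc1[P+](c1ccccc1)(c1ccccc1)C[C@H](C)CS(=O)(=O)c1ccccc1 | intermediate
20 | ethyl 3-oxobutanoate | CCOC(=O)CC(C)=O | starting material
21 | ethyl 2-ethyl-3-oxobutanoate (racemic) | CCOC(=O)C(CC)C(C)=O | intermediate
22 | sodium lithium dianion of 21 (not isolated) | [Na+].[Li+].CCOC(=O)C(CC)=C([O-])[CH2-] | intermediate
23 | ethyl 5-(benzyloxy)-2-ethyl-3-oxopentanoate (racemic) | CCOC(=O)C(CC)C(=O)CCOCc1ccccc1 | intermediate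
24 | ethyl (2S,3R)-5-(benzyloxy)-2-ethyl-3-hydroxypentanoate | CC[C@H](C(=O)OCC)[C@H](O)CCOCc1ccccc1 | intermediate
25 | (2R,3R)-5-(benzyloxy)-2-ethylpentane-1,3-diol | CC[C@H](CO)[C@H](O)CCOCc1ccccc1 | intermediate
26 | (4R,5R)-4-[2-(benzyloxy)ethyl]-5-ethyl-2,2-dimethyl-1,3-dioxane | CC[C@H](CO1)[C@H](OC1(C)C)CCOCc1ccccc1 | intermediate
27 | 2-[(4R,5R)-5-ethyl-2,2-dimethyl-1,3-dioxan-4-yl]ethan-1-ol | CC[C@H](CO1)[C@H](OC1(C)C)CCO | intermediate
28 | 2-[(4R,5R)-5-ethyl-2,2-dimethyl-1,3-dioxan-4-yl]acetaldehyde (not isolated) | CC[C@H](CO1)[C@H](OC1(C)C)CC=O | intermediate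
29 | (2S,3R)-1-[(4R,5R)-5-ethyl-2,2-dimethyl-1,3-dioxan-4-yl]-3-methylpent-4-en-2-ol | CC[C@H](CO1)[C@H](OC1(C)C)C[C@H](O)[C@H](C)C=C | intermediate
30 | tert-butyl{[(2S,3R)-1-[(4R,5R)-5-ethyl-2,2-dimethyl-1,3-dioxan-4-yl]-3-methylpent-4-en-2-yl]oxy}dimethylsilane | CC[C@H](CO1)[C@H](OC1(C)C)C[C@H](O[Si](C)(C)C(C)(C)C)[C@H](C)C=C | intermediate
31 | secondary ozonide (1,2,4-trioxolane) of 30 (not isolated) | CC[C@H](CO1)[C@H](OC1(C)C)C[C@H](O[Si](C)(C)C(C)(C)C)[C@H](C)C1OCOO1 | intermediate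
32 | (2S,3S)-3-[(tert-butyldimethylsilyl)oxy]-4-[(4R,5R)-5-ethyl-2,2-dimethyl-1,3-dioxan-4-yl]-2-methylbutanal | CC[C@H](CO1)[C@H](OC1(C)C)C[C@H](O[Si](C)(C)C(C)(C)C)[C@H](C)C=O | intermediate
33 | [(2S)-2-methyl-3-(phenylsulfonyl)propylidene]triphenylphosphorane (not isolated) | c1ccccc1P(c1ccccc1)(c1ccccc1)=C[C@H](C)CS(=O)(=O)c1ccccc1 | intermediate
34 | {[(2S,3Z,5R,6S)-6-[(tert-butyldimethylsilyl)oxy]-7-[(4R,5R)-5-ethyl-2,2-dimethyl-1,3-dioxan-4-yl]-2,5-dimethylhept-3-en-1-yl]sulfonyl}benzene | CC[C@H](CO1)[C@H](OC1(C)C)C[C@H](O[Si](C)(C)C(C)(C)C)[C@H](C)/C=C\[C@H](C)CS(=O)(=O)c1ccccc1 | intermediate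
35 | {[(2S,5R,6S)-6-[(tert-butyldimethylsilyl)oxy]-7-[(4R,5R)-5-ethyl-2,2-dimethyl-1,3-dioxan-4-yl]-2,5-dimethylheptyl]sulfonyl}benzene | CC[C@H](CO1)[C@H](OC1(C)C)C[C@H](O[Si](C)(C)C(C)(C)C)[C@H](C)CC[C@H](C)CS(=O)(=O)c1ccccc1 | intermediate
36 | α-lithio derivative of sulfone 35 (not isolated) | CC[C@H](CO1)[C@H](OC1(C)C)C[C@H](O[Si](C)(C)C(C)(C)C)[C@H](C)CC[C@H](C)[CH-]S(=O)(=O)c1ccccc1.[Li+] | intermediate
37 | {[(1R,5R,6R)-6-[(3RS,4S,7R,8S)-8-[(tert-butyldimethylsilyl)oxy]-9-[(4R,5R)-5-ethyl-2,2-dimethyl-1,3-dioxan-4-yl]-4,7-dimethyl-3-(phenylsulfonyl)nonyl]-5-ethyl-4,4-dimethoxy-1,6-dimethylcyclohex-2-en-1-yl]oxy}triethylsilane | CC[C@H](CO1)[C@H](OC1(C)C)C[C@H](O[Si](C)(C)C(C)(C)C)[C@H](C)CC[C@H](C)C(S(=O)(=O)c1ccccc1)CC[C@]1(C)[C@@H](CC)C(OC)(OC)C=C[C@@]1(C)O[Si](CC)(CC)CC | intermediate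
38 | {[(1R,5R,6R)-6-[(4R,7R,8S)-8-[(tert-butyldimethylsilyl)oxy]-9-[(4R,5R)-5-ethyl-2,2-dimethyl-1,3-dioxan-4-yl]-4,7-dimethylnonyl]-5-ethyl-4,4-dimethoxy-1,6-dimethylcyclohex-2-en-1-yl]oxy}triethylsilane | CC[C@H](CO1)[C@H](OC1(C)C)C[C@H](O[Si](C)(C)C(C)(C)C)[C@H](C)CC[C@H](C)CCC[C@]1(C)[C@@H](CC)C(OC)(OC)C=C[C@@]1(C)O[Si](CC)(CC)CC | intermediate
39 | (4R,5R,6R)-5-[(4R,7R,8S,10R,11R)-8,10-dihydroxy-11-(hydroxymethyl)-4,7-dimethyltridecyl]-6-ethyl-4-hydroxy-4,5-dimethylcyclohex-2-en-1-one | CC[C@H](CO)[C@H](O)C[C@H](O)[C@H](C)CC[C@H](C)CCC[C@]1(C)[C@@H](CC)C(=O)C=C[C@@]1(C)O | target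

## Step count and risks

Total: 28 steps. Longest linear sequence: 14 steps (20 → 39, steps 15 to 28); the ring branch (steps 1 to 8) and the C8–C10 branch (steps 9 to 14) each join it late.

The three steps most likely to fail are 4, 17 and 26.

Step 4 rests on a conformational argument and could give the C1 epimer if MeLi in fact enters syn to the ethyl group. The fallback reverses the order in which carbon and oxygen are attached, so that the same facial preference then gives the right isomer. It sets out from 6, which is methylenated (Ph3PCH3Br, KOt-Bu, toluene, 90 °C) to (4R,5R)-4-ethyl-3,3-dimethoxy-5-methyl-6-methylidene-5-(prop-2-en-1-yl)cyclohex-1-ene F1. m-CPBA with NaHCO3 (CH2Cl2, 0 °C) epoxidises the exocyclic 1,1-disubstituted alkene, the most electron-rich of the three, to (3R,7R,8R)-7-ethyl-6,6-dimethoxy-8-methyl-8-(prop-2-en-1-yl)-1-oxaspiro[2.5]oct-4-ene F2. LiEt3BH (THF, 0 °C) opens the epoxide at its CH2 end and the sequence comes back to the route at 7.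

Step 17 depends on finding a ketoreductase that accepts the bulky α-ethyl keto ester and gives the syn pair. The fallback replaces the enzyme by homogeneous hydrogenation and sets out from 23: RuCl2[(R)-BINAP] (H2 50 bar, EtOH, 50 °C) fixes C3 as R whatever the configuration at C2 and gives roughly equal amounts of 24 and its C2 epimer, ethyl (2R,3R)-5-(benzyloxy)-2-ethyl-3-hydroxypentanoate F3. Chromatography gives 24, where the route is rejoined, and F3 is oxidised back to 23 with Dess–Martin periodinane and recycled.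

Step 26 is an SN2 reaction between two large partners at a primary iodide with a quaternary carbon two atoms away, and it may be slow or give elimination. The fallback forms the same bond by carbonyl addition instead and sets out from 35 and aldehyde 10. Lithiated 35 (n-BuLi, THF, −78 °C) adds to 10 and the alkoxide is trapped with Ac2O to give the (2RS,3RS)-2-acetoxy-3-(phenylsulfonyl) analogue of 37, F4. Na(Hg) with Na2HPO4 (MeOH/THF, −20 °C) eliminates it (Julia–Lythgoe olefination) to the (2E)-non-2-enyl analogue of 38, F5. Diimide (2-nitrobenzenesulfonohydrazide, Et3N, CH2Cl2, rt) then reduces the open-chain alkene in preference to the ring alkene, which is shielded by two fully substituted carbons, and the sequence comes back to the route at 38.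

Further compounds

F1 | step 4 | (4R,5R)-4-ethyl-3,3-dimethoxy-5-methyl-6-methylidene-5-(prop-2-en-1-yl)cyclohex-1-ene | C=CC[C@]1(C)[C@@H](CC)C(OC)(OC)C=CC1=C
F2 | step 4 | (3R,7R,8R)-7-ethyl-6,6-dimethoxy-8-methyl-8-(prop-2-en-1-yl)-1-oxaspiro[2.5]oct-4-ene | C=CC[C@]1(C)[C@@H](CC)C(OC)(OC)C=C[C@@]1(C2)O2
F3 | step 17 | ethyl (2R,3R)-5-(benzyloxy)-2-ethyl-3-hydroxypentanoate | CC[C@@H](C(=O)OCC)[C@H](O)CCOCc1ccccc1
F4 | step 26 | {[(1R,5R,6R)-6-[(2RS,3RS,4S,7R,8S)-2-acetoxy-8-[(tert-butyldimethylsilyl)oxy]-9-[(4R,5R)-5-ethyl-2,2-dimethyl-1,3-dioxan-4-yl]-4,7-dimethyl-3-(phenylsulfonyl)nonyl]-5-ethyl-4,4-dimethoxy-1,6-dimethylcyclohex-2-en-1-yl]oxy}triethylsilane | CC[C@H](CO1)[C@H](OC1(C)C)C[C@H](O[Si](C)(C)C(C)(C)C)[C@H](C)CC[C@H](C)C(S(=O)(=O)c1ccccc1)C(OC(C)=O)C[C@]1(C)[C@@H](CC)C(OC)(OC)C=C[C@@]1(C)O[Si](CC)(CC)CC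
F5 | step 26 | {[(1R,5R,6R)-6-[(2E,4S,7R,8S)-8-[(tert-butyldimethylsilyl)oxy]-9-[(4R,5R)-5-ethyl-2,2-dimethyl-1,3-dioxan-4-yl]-4,7-dimethylnon-2-en-1-yl]-5-ethyl-4,4-dimethoxy-1,6-dimethylcyclohex-2-en-1-yl]oxy}triethylsilane | CC[C@H](CO1)[C@H](OC1(C)C)C[C@H](O[Si](C)(C)C(C)(C)C)[C@H](C)CC[C@H](C)/C=C/C[C@]1(C)[C@@H](CC)C(OC)(OC)C=C[C@@]1(C)O[Si](CC)(CC)CC
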